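**Plan**

1. Retrosynthetic cuts, in order: O1–C2 of ring C (intramolecular Mitsunobu etherification), C4–C4a (aryllithium plus Weinreb amide), N–CH3, then N–C6' and C2'–C3' of the piperidine (N-sulfinyl aldimine plus 4-chlorobutyl Grignard), and last the formyl carbon on ring A.
2. Enabling feature: the ring oxygen O1 on C8a lies para to the piperidine-bearing C6, so ring A with the same group on O5 and O7 is two-fold symmetric about the C6···C8a axis. Its two free CH positions (future C4a and C8) are equivalent and O1 is the unique oxygen, so acylation at either CH and closure through O1 can only give the 6-substituted flavanone, never the 8-isomer.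
3. Forward order: ring A is bought, the piperidine ring is built on it (steps 3–6), the three-carbon chain carrying ring B is attached as an aryl ketone (step 9), and the pyranone ring C is closed last (step 11).
4. Stereochemistry: C2' (R) comes from (S)-tert-butanesulfinamide in the Grignard addition; C2 (S) comes from commercial ethyl (R)-3-hydroxy-3-phenylpropanoate, inverted in the ring closure.
5. Helpers and their removal: MOM on O1 (protection, then lithiation director; removed in step 10), the C2 hydroxyl kept at the alcohol oxidation level as leaving group (lost in step 11), benzyl ethers on O5 and O7 (removed in step 12).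

Key step: step 11

Remark: flavanone numbering (O1, C2, C3, C4, C4a, C5–C8, C8a) is used for the target and primed numbers for the piperidine; 3,5-bis(benzyloxy)phenol and ethyl (R)-3-hydroxy-3-phenylpropanoate are taken as purchasable.

**Route**

Step 1
Reactants: 1 3,5-bis(benzyloxy)phenol
Product: 3 2,6-bis(benzyloxy)-4-hydroxybenzaldehyde, via iminium chloride 2 (not isolated)
Conditions: POCl3, DMF, MeCN, 0 °C to rt; then H2O, 50 °C
Reagents that add atoms: N,N-dimethylformamide CN(C)C=O; water O
Why: Vilsmeier–Haack formylation of a phloroglucinol diether should occur mainly para to the free hydroxyl (between the two benzyloxy groups), and water hydrolyses iminium salt 2 to the aldehyde; the minor hydrogen-bonded ortho isomer is removed by chromatography.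

Step 2
Reactants: 3 2,6-bis(benzyloxy)-4-hydroxybenzaldehyde
Product: 4 2,6-bis(benzyloxy)-4-(methoxymethoxy)benzaldehyde
Conditions: MOMCl, i-Pr2NEt, CH2Cl2, 0 °C to rt
Reagents that add atoms: chloromethyl methyl ether COCCl
Why: Williamson-type O-alkylation of the only phenol; the MOM acetal masks the future O1 through the organometallic steps and later directs ring lithiation.

Step 3
Reactants: 4 2,6-bis(benzyloxy)-4-(methoxymethoxy)benzaldehyde; 5 (S)-2-methylpropane-2-sulfinamide
Product: 6 (S)-N-[(E)-[2,6-bis(benzyloxy)-4-(methoxymethoxy)phenyl]methylidene]-2-methylpropane-2-sulfinamide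
Conditions: Ti(OEt)4, THF, 60 °C
Reagents that add atoms: none
Why: Ti(OEt)4 acts as Lewis acid and water scavenger in the condensation of the aldehyde with tert-butanesulfinamide, giving the (E)-N-sulfinyl aldimine without touching the sulfur configuration.

Step 4
Reactants: 6 the (S,E)-N-sulfinyl aldimine; 7 1-bromo-4-chlorobutane
Product: 9 (S)-N-[(1R)-1-[2,6-bis(benzyloxy)-4-(methoxymethoxy)phenyl]-5-chloropentyl]-2-methylpropane-2-sulfinamide, via 4-chlorobutylmagnesium bromide 8 (not isolated)
Conditions: 7, Mg, THF, rt; then 6, CH2Cl2, −48 °C to rt; then aq NH4Cl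
Reagents that add atoms: none
Why: Grignard 1,2-addition to an N-tert-butanesulfinyl aldimine in a non-coordinating solvent, through a six-membered chair transition state (Mg on the sulfinyl oxygen, tert-butyl equatorial), should deliver the 4-chlorobutyl group to the face that makes the new benzylic carbon (R) for the (S)-sulfinyl (E)-aryl aldimine; magnesium inserts into C–Br and leaves C–Cl for the ring closure.

Step 5
Reactants: 9 the (S,R)-sulfinamide
Product: 11 (2R)-2-[2,6-bis(benzyloxy)-4-(methoxymethoxy)phenyl]piperidine, via N-sulfinylpiperidine 10 (not isolated)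
Conditions: KN(SiMe3)2, THF, 0 to 40 °C; then HCl (4 M in dioxane), MeOH, 0 °C, 20 min; then aq NaHCO3
Reagents that add atoms: none
Why: Intramolecular N-alkylation of the sulfinamide anion (6-exo-tet SN2) closes the piperidine without touching the stereocentre, and brief cold methanolic HCl then cleaves the N–S bond while the aryl MOM ether, which needs longer or warmer acid, should survive.

Step 6
Reactants: 11 (2R)-2-[2,6-bis(benzyloxy)-4-(methoxymethoxy)phenyl]piperidine
Product: 12 (2R)-2-[2,6-bis(benzyloxy)-4-(methoxymethoxy)phenyl]-1-methylpiperidine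
Conditions: aq HCHO, NaBH(OAc)3, ClCH2CH2Cl, rt
Reagents that add atoms: formaldehyde C=O
Why: Reductive amination methylates the secondary amine through its iminium ion; with no free phenol present, Mannich attack of the iminium on the electron-rich ring is not expected.

Step 7
Reactants: 13 ethyl (3R)-3-hydroxy-3-phenylpropanoate
Product: 14 ethyl (3R)-3-[(tert-butyldimethylsilyl)oxy]-3-phenylpropanoate
Conditions: TBSCl, imidazole, DMF, rt
Reagents that add atoms: tert-butyldimethylsilyl chloride CC(C)(C)[Si](C)(C)Cl
Why: Imidazole-promoted silylation of the secondary benzylic alcohol; no bond to the stereocentre is broken.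

Step 8
Reactants: 14 ethyl (3R)-3-[(tert-butyldimethylsilyl)oxy]-3-phenylpropanoate
Product: 15 (3R)-3-[(tert-butyldimethylsilyl)oxy]-N-methoxy-N-methyl-3-phenylpropanamide
Conditions: MeNHOMe·HCl, i-PrMgCl, THF, −20 to 0 °C
Reagents that add atoms: N,O-dimethylhydroxylamine hydrochloride CNOC.Cl
Why: Direct ester aminolysis by the chloromagnesium amide of N,O-dimethylhydroxylamine gives the Weinreb amide at low temperature, where the β-silyloxy ester should not eliminate.

Step 9
Reactants: 12 (2R)-2-[2,6-bis(benzyloxy)-4-(methoxymethoxy)phenyl]-1-methylpiperidine; 15 the (R)-Weinreb amide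
Product: 17 (3R)-1-{2,4-bis(benzyloxy)-6-(methoxymethoxy)-3-[(2R)-1-methylpiperidin-2-yl]phenyl}-3-[(tert-butyldimethylsilyl)oxy]-3-phenylpropan-1-one, via aryllithium 16 (not isolated)
Conditions: n-BuLi, THF, 0 °C, 1 h; then 15, −78 to 0 °C; then H2O
Reagents that add atoms: none
Why: Directed ortho-metalation puts lithium on the CH between the MOM and benzyloxy oxygens (the two such positions are equivalent by rotation about the aryl–piperidine bond), and the aryllithium adds once to the Weinreb amide because the chelated tetrahedral adduct survives until quench (Weinreb ketone synthesis), forming the C4–C4a bond.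

Step 10
Reactants: 17 the MOM/TBS-protected aryl ketone
Product: 18 (3R)-1-{2,4-bis(benzyloxy)-6-hydroxy-3-[(2R)-1-methylpiperidin-2-yl]phenyl}-3-hydroxy-3-phenylpropan-1-one
Conditions: HCl (1.25 M in MeOH), 0 °C to rt; then aq NaHCO3
Reagents that add atoms: none
Why: Acid-catalysed methanolysis removes the MOM acetal (made labile by the ortho acyl group) and the TBS ether in one operation, while the benzyl ethers, the β-hydroxy ketone and both stereocentres should be stable at this temperature.

Step 11
Reactants: 18 the phenolic (R)-β-hydroxy ketone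
Product: 20 (2S)-5,7-bis(benzyloxy)-6-[(2R)-1-methylpiperidin-2-yl]-2-phenyl-2,3-dihydro-4H-chromen-4-one, via alkoxyphosphonium phenoxide 19 (not isolated)
Conditions: PPh3, DIAD, THF, 0 °C to rt, slow addition of DIAD
Reagents that add atoms: none
Why: PPh3 and DIAD form a betaine that deprotonates the only free phenol (O1–H, acidified by the ortho acyl group) and turns the (R)-benzylic hydroxyl into an alkoxyphosphonium leaving group (19), which the phenoxide displaces intramolecularly with loss of Ph3P=O. The closest known reaction type is the intramolecular Mitsunobu etherification of 1-(2-hydroxyaryl)-3-hydroxyalkan-1-ones to 2-substituted chroman-4-ones. Ring C closes in the 6-exo-tet mode, with O1 as nucleophile and C2 as electrophile. C2 is the only new stereocentre, and its (S) configuration follows from SN2 inversion of the (R)-carbinol carbon taken from the chiral-pool ester; the piperidine centre is a spectator. The step needs substitution to win over E1cB elimination toward the chalcone and over SN1 ionisation: the phenoxide held next to the carbinol by the aryl ketone (six-membered transition state), an unsubstituted phenyl group that stabilises a cation only weakly, low temperature and slow DIAD addition serve this. Regiochemistry needs no control here, because O5 and O7 are benzylated and only the oxygen para to the piperidine carbon is free, so only the 6-substituted flavanone can form.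

Step 12
Reactants: 20 the 5,7-bis(benzyloxy)flavanone
Product: 21 (2S)-5,7-dihydroxy-6-[(2R)-1-methylpiperidin-2-yl]-2-phenyl-2,3-dihydro-4H-chromen-4-one
Conditions: H2 (1 atm), Pd/C, EtOAc–MeOH, rt
Reagents that add atoms: none
Why: Hydrogenolysis of the two aryl benzyl ethers under neutral conditions, which should neither open the flavanone ring nor epimerise C2; the hindered tertiary benzylic C–N bond and the cyclic C2–O1 bond are cleaved far more slowly than O-benzyl groups.

**Compound list**

1 | 3,5-bis(benzyloxy)phenol | Oc1cc(OCc2ccccc2)cc(OCc2ccccc2)c1 | starting material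
2 | [2,6-bis(benzyloxy)-4-hydroxybenzylidene]dimethyliminium chloride | C[N+](C)=Cc1c(OCc2ccccc2)cc(O)cc1OCc1ccccc1.[Cl-] | intermediate (not isolated)
3 | 2,6-bis(benzyloxy)-4-hydroxybenzaldehyde | O=Cc1c(OCc2ccccc2)cc(O)cc1OCc1ccccc1 | intermediate
4 | 2,6-bis(benzyloxy)-4-(methoxymethoxy)benzaldehyde | COCOc1cc(OCc2ccccc2)c(C=O)c(OCc2ccccc2)c1 | intermediate
5 | (S)-2-methylpropane-2-sulfinamide | CC(C)(C)[S@](=O)N | starting material
6 | (S)-N-[(E)-[2,6-bis(benzyloxy)-4-(methoxymethoxy)phenyl]methylidene]-2-methylpropane-2-sulfinamide | CC(C)(C)[S@](=O)/N=C/c1c(OCc2ccccc2)cc(OCOC)cc1OCc1ccccc1 | intermediate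
7 | 1-bromo-4-chlorobutane | ClCCCCBr | starting material
8 | 4-chlorobutylmagnesium bromide | ClCCCC[Mg]Br | intermediate (not isolated)
9 | (S)-N-[(1R)-1-[2,6-bis(benzyloxy)-4-(methoxymethoxy)phenyl]-5-chloropentyl]-2-methylpropane-2-sulfinamide | CC(C)(C)[S@](=O)N[C@H](CCCCCl)c1c(OCc2ccccc2)cc(OCOC)cc1OCc1ccccc1 | intermediate
10 | (2R)-2-[2,6-bis(benzyloxy)-4-(methoxymethoxy)phenyl]-1-[(S)-tert-butylsulfinyl]piperidine | CC(C)(C)[S@](=O)N1CCCC[C@@H]1c1c(OCc2ccccc2)cc(OCOC)cc1OCc1ccccc1 | intermediate (not isolated)
11 | (2R)-2-[2,6-bis(benzyloxy)-4-(methoxymethoxy)phenyl]piperidine | N1CCCC[C@@H]1c1c(OCc2ccccc2)cc(OCOC)cc1OCc1ccccc1 | intermediate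
12 | (2R)-2-[2,6-bis(benzyloxy)-4-(methoxymethoxy)phenyl]-1-methylpiperidine | CN1CCCC[C@@H]1c1c(OCc2ccccc2)cc(OCOC)cc1OCc1ccccc1 | intermediate
13 | ethyl (3R)-3-hydroxy-3-phenylpropanoate | CCOC(=O)C[C@@H](O)c1ccccc1 | starting material
14 | ethyl (3R)-3-[(tert-butyldimethylsilyl)oxy]-3-phenylpropanoate | CCOC(=O)C[C@@H](O[Si](C)(C)C(C)(C)C)c1ccccc1 | intermediate
15 | (3R)-3-[(tert-butyldimethylsilyl)oxy]-N-methoxy-N-methyl-3-phenylpropanamide | CON(C)C(=O)C[C@@H](O[Si](C)(C)C(C)(C)C)c1ccccc1 | intermediate
16 | {2,4-bis(benzyloxy)-6-(methoxymethoxy)-3-[(2R)-1-methylpiperidin-2-yl]phenyl}lithium | CN1CCCC[C@@H]1c1c(OCc2ccccc2)cc(OCOC)c([Li])c1OCc1ccccc1 | intermediate (not isolated)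
17 | (3R)-1-{2,4-bis(benzyloxy)-6-(methoxymethoxy)-3-[(2R)-1-methylpiperidin-2-yl]phenyl}-3-[(tert-butyldimethylsilyl)oxy]-3-phenylpropan-1-one | CN1CCCC[C@@H]1c1c(OCc2ccccc2)cc(OCOC)c(C(=O)C[C@@H](O[Si](C)(C)C(C)(C)C)c2ccccc2)c1OCc1ccccc1 | intermediate
18 | (3R)-1-{2,4-bis(benzyloxy)-6-hydroxy-3-[(2R)-1-methylpiperidin-2-yl]phenyl}-3-hydroxy-3-phenylpropan-1-one | CN1CCCC[C@@H]1c1c(OCc2ccccc2)cc(O)c(C(=O)C[C@@H](O)c2ccccc2)c1OCc1ccccc1 | intermediate
19 | [(1R)-3-{2,4-bis(benzyloxy)-3-[(2R)-1-methylpiperidin-2-yl]-6-oxidophenyl}-3-oxo-1-phenylpropoxy]triphenylphosphonium (zwitterion) | CN1CCCC[C@@H]1c1c(OCc2ccccc2)cc([O-])c(C(=O)C[C@@H](O[P+](c2ccccc2)(c2ccccc2)c2ccccc2)c2ccccc2)c1OCc1ccccc1 | intermediate (not isolated)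
20 | (2S)-5,7-bis(benzyloxy)-6-[(2R)-1-methylpiperidin-2-yl]-2-phenyl-2,3-dihydro-4H-chromen-4-one | CN1CCCC[C@@H]1c1c(OCc2ccccc2)cc2c(c1OCc1ccccc1)C(=O)C[C@@H](c1ccccc1)O2 | intermediate
21 | (2S)-5,7-dihydroxy-6-[(2R)-1-methylpiperidin-2-yl]-2-phenyl-2,3-dihydro-4H-chromen-4-one | CN1CCCC[C@@H]1c1c(O)cc2c(c1O)C(=O)C[C@@H](c1ccccc1)O2 | target

**Step count and risks**

Total step count: 12. Longest linear sequence: 10 steps (steps 1–6 and 9–12, from 1 to 21); steps 7 and 8 prepare fragment 15.

Steps most likely to fail:

1. Step 11 (ring closure). The activated β-hydroxy ketone may lose the phosphonium oxide by E1cB elimination to the chalcone, or ionise partly at the benzylic carbon, which would cost yield or enantiopurity. Fallback: setting out from 18, KOH in EtOH at rt should dehydrate the aldol to the 2'-hydroxychalcone (E)-1-{2,4-bis(benzyloxy)-6-hydroxy-3-[(2R)-1-methylpiperidin-2-yl]phenyl}-3-phenylprop-2-en-1-one F1. An enantioselective intramolecular oxa-Michael addition (6-endo-trig) catalysed by a bifunctional cinchona-alkaloid thiourea (10 mol%, toluene, −20 °C) then closes ring C under catalyst control, returning to the route at 20. The quinine- or quinidine-derived pseudoenantiomer would be chosen for the 2S sense, and only modest selectivity is to be expected for an unactivated, electron-rich chalcone.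

2. Step 4 (Grignard addition). The ortho benzyloxy groups may coordinate magnesium and disturb the chelated transition state, giving poor facial selectivity, or the hindered electron-rich aldimine may react sluggishly. Fallback: setting out from 4, addition of Grignard reagent 8 gives racemic 1-[2,6-bis(benzyloxy)-4-(methoxymethoxy)phenyl]-5-chloropentan-1-ol F2, and Dess–Martin oxidation gives 1-[2,6-bis(benzyloxy)-4-(methoxymethoxy)phenyl]-5-chloropentan-1-one F3. Condensation with 5 (Ti(OEt)4, THF, 70 °C) gives the N-sulfinyl ketimine (S)-N-{(1E)-1-[2,6-bis(benzyloxy)-4-(methoxymethoxy)phenyl]-5-chloropentylidene}-2-methylpropane-2-sulfinamide F4. Reduction with LiBH(s-Bu)3 (THF, −78 °C, open transition state) should then set the (R) carbon by hydride delivery, returning to the route at 9.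

3. Step 9 (lithiation and acylation). n-BuLi may deprotonate a benzylic OCH2 of a benzyl ether (followed by Wittig rearrangement) instead of the ring CH, so that little aryllithium reaches the amide. Fallback: setting out from 12, electrophilic bromination (NBS, MeCN, −20 °C, amine masked as its trifluoroacetate salt) at either of the two equivalent free ring positions should give (2R)-2-[2,6-bis(benzyloxy)-3-bromo-4-(methoxymethoxy)phenyl]-1-methylpiperidine F5. Bromine–lithium exchange (n-BuLi, THF, −78 °C) then gives the same aryllithium 16 without a deprotonation step, and addition of 15 returns to the route at 17.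

**Further compounds**

F1 | step 11 | (E)-1-{2,4-bis(benzyloxy)-6-hydroxy-3-[(2R)-1-methylpiperidin-2-yl]phenyl}-3-phenylprop-2-en-1-one | CN1CCCC[C@@H]1c1c(OCc2ccccc2)cc(O)c(C(=O)/C=C/c2ccccc2)c1OCc1ccccc1
F2 | step 4 | 1-[2,6-bis(benzyloxy)-4-(methoxymethoxy)phenyl]-5-chloropentan-1-ol (racemic) | OC(CCCCCl)c1c(OCc2ccccc2)cc(OCOC)cc1OCc1ccccc1
F3 | step 4 | 1-[2,6-bis(benzyloxy)-4-(methoxymethoxy)phenyl]-5-chloropentan-1-one | O=C(CCCCCl)c1c(OCc2ccccc2)cc(OCOC)cc1OCc1ccccc1
F4 | step 4 | (S)-N-{(1E)-1-[2,6-bis(benzyloxy)-4-(methoxymethoxy)phenyl]-5-chloropentylidene}-2-methylpropane-2-sulfinamide | CC(C)(C)[S@](=O)/N=C(\CCCCCl)c1c(OCc2ccccc2)cc(OCOC)cc1OCc1ccccc1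
F5 | step 9 | (2R)-2-[2,6-bis(benzyloxy)-3-bromo-4-(methoxymethoxy)phenyl]-1-methylpiperidine | CN1CCCC[C@@H]1c1c(OCc2ccccc2)cc(OCOC)c(Br)c1OCc1ccccc1
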